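Temperature was where I began. The earlier runs stood at two temperatures, and each levelled off with substrate left in the flask.

| flask | substrate | coupling partner | catalyst | temperature | remark | time |
|---|---|---|---|---|---|---|
| summer | 10 mM | 7 mM | 50 µM | 95 °C | run made earlier |  |
| autumn | 10 mM | 3.5 mM | 50 µM | 110 °C | run made earlier |  |
| spring | 10 mM | 5.2 mM | 50 µM | 95 °C | run made earlier |  |
| south-west | 10 mM (in portions, 3, over 4.0 min) | 7.00 mM | 50 µM | 110 °C | first portion at the start, last at 4.0 min | 6.0 min |
| north-east | 10 mM | 7.00 mM | 50 µM | 110 °C | everything together at the start | 6.0 min |
| south | 10 mM (fed, over 4.0 min) | 7.00 mM | 50 µM |  | the addition at 90 °C, then warmed to 110 °C; the feed brings no volume worth counting | 6.0 min |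
| east | 10 mM (fed, over 4.0 min) | 7.00 mM | 50 µM | 110 °C | all else is in the flask from the start; the feed brings no volume worth counting | 6.0 min |

| run | time / min | target / % | substrate / % |
|---|---|---|---|
| summer | 2.00 | 60.3 | 40.1 |
| summer | 3.00 | 63.1 | 37.0 |
| summer | 5.00 | 66.5 | 34.2 |
| summer | 6.00 | 65.8 | 34.1 |
| summer | 8.00 | 66.6 | 33.7 |
| summer | 10.0 | 66.5 | 33.5 |
| summer | 12.0 | 65.8 | 33.9 |
| autumn | 0.200 | 13.2 | 87.2 |
| autumn | 0.500 | 22.0 | 77.9 |
| autumn | 1.00 | 27.4 | 71.9 |
| autumn | 1.50 | 29.9 | 70.4 |
| autumn | 2.00 | 30.5 | 69.8 |
| autumn | 3.00 | 30.8 | 69.8 |
| autumn | 4.00 | 31.3 | 69.4 |
| spring | 0.417 | 25.7 | 74.5 |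
| spring | 1.00 | 39.3 | 60.6 |
| spring | 2.00 | 46.5 | 53.7 |
| spring | 3.00 | 48.7 | 51.7 |
| spring | 4.00 | 49.4 | 50.7 |
| spring | 6.00 | 49.7 | 50.0 |
| spring | 8.00 | 49.3 | 50.4 |

(standard deviation of a reading: 0.3 percentage points)

- the numbers in the tables scatter with a standard deviation of 0.3 percentage points
- on the list of suspects stand: substrate + coupling partner + catalyst -> catalyst + target; coupling partner -> decomposed reagent

1. which flask leads in amount of target, in percent of the substrate charged ("all alike" within 1.5 percentage points) (south-west / north-east / south / east / all alike)
2. how much target is there at the end, in percent of the substrate charged: south-west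
3. how much target is there at the end, in percent of the substrate charged: north-east
4. how much target is there at the end, in percent of the substrate charged: south
5. how much target is there at the end, in percent of the substrate charged: east

On the list of suspects, coupling partner can leave by two steps: it couples with substrate under the catalyst to give target, or it decomposes by itself. Coupling goes with [substrate] and decomposition doesn't, so I expected the share going to target to be [substrate]/([substrate] + r), where r is a selectivity factor in concentration units. Summed over a run with everything in the flask from the start, up to its plateau, the coupling partner lost to decomposition is then r times the logarithm of substrate at the start over substrate at the end.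

In the autumn run, at 110 °C, 3.5 mM of coupling partner was charged and 3.06 mM of substrate had been consumed by 4.00 min. So the reading 1.20 mM is the [substrate] at which coupling partner couples as fast as it decomposes, the break-even substrate. The summer run gave 0.320 mM at 95 °C.

For north-east I took two extremes. With the whole coupling partner charge shared at the opening [substrate] of 10 mM, target reaches 62.5%. Shared at the lowest [substrate] possible, 3.00 mM, it reaches 49.9%. I expected the real flask nearer the upper figure: at the opening the share going to target is 89.3%, against 71.4% at the lowest [substrate], and I took the opening minutes to carry most of the coupling partner. A feed starts from nil substrate, so east begins below its r, while south is fed at 90 °C, cooler than the summer run, whose reading of r was already smaller than the autumn one by a factor of 3.75.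

The forecast named south as leader, with south-west at 44%, north-east at 60%, south at 61% and east at 41%, holding that “Decomposition is much more temperature-sensitive than coupling”. Its ratio at 110 °C read 1.1 mM against my 1.20 mM.

The flasks gave south-west 43.1%, north-east 59.5%, south 61.0% and east 39.5%, so south led.

    substrate + coupling partner + catalyst → catalyst + target (k = 86000 M⁻² s⁻¹, Ea = 21.0 kJ mol⁻¹)
    coupling partner → decomposed reagent (k = 0.00500 s⁻¹, Ea = 119 kJ mol⁻¹)
    (constants at 110 °C)

South finished 22 percentage points above east, and with the loss of coupling partner to decomposed reagent taken away that difference is −0.53 points. Over the first 4.0 min the mean [substrate] was 2.40 mM in south and 2.75 mM in east, which is 7.50 times the summer reading of r in south and 2.29 times the autumn reading in east. East's answer had moved by 5 points, out of the forecast's range, at a coupling partner charge of 5.99 mM or 8.06 mM. In north-east, r times the logarithm of substrate charged over substrate left gives 1.09 mM lost to decomposition, and that flask held 1.05 mM of decomposed reagent at 6.00 min.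

All runs stem from a simulated flask for substances that don't exist, noise included.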